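## Retrosynthetic overview

- **Feature:** in ring B, C3–C3a and O1–C7a reach two neighbouring carbons of ring A. O1, C2 (bearing ring C), C3 and the 3-methyl group map onto the oxygen, carbonyl carbon, alpha carbon and methyl of 3,4,5-trimethoxypropiophenone.
- **Side chain:** the (E)-propenyl group at C5 comes from an aldehyde by Julia–Kocienski olefination. The aldehyde comes from a C5 methyl ester carried from the start.
- **Stereocentres:** trans-(2R,3R) comes from cis-(2S,3R) by epimerisation at C2. The cis compound comes from the flat benzofuran by enantioselective hydrogenation.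
- **Ring B:** the benzofuran comes from the propiophenone and an ortho-iodoaryl triflate in one palladium domino (C-arylation at C–I, then O-arylation at C–OTf). The triflate is made from methyl vanillate in two steps.
- **Ring order:** rings A and C are bought, and ring B is the only ring formed (step 3).

Key step: step 3

Assumption: the (R,R) antipode of the carbene ligand is taken to deliver hydrogen to the face that gives (2S,3R); a pilot run should check the sense of induction, and the equally available (S,S) ligand is used if it proves opposite.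

## Route

Step 1
Reactants: 1 methyl vanillate (methyl 4-hydroxy-3-methoxybenzoate)
Product: 2 methyl 4-hydroxy-3-iodo-5-methoxybenzoate
Conditions: NIS (1.05 equiv), CF3CO2H (10 mol %), MeCN, rt
Reagents that add atoms: N-iodosuccinimide, O=C1CCC(=O)N1I
Why: Electrophilic aromatic iodination, in which the free hydroxyl is the strongest director and its only open ortho position takes the iodine because the para position carries the ester.

Step 2
Reactants: 2 methyl 4-hydroxy-3-iodo-5-methoxybenzoate
Product: 3 methyl 3-iodo-5-methoxy-4-(trifluoromethylsulfonyloxy)benzoate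
Conditions: Tf2O (1.2 equiv), pyridine (2.5 equiv), CH2Cl2, 0 °C
Reagents that add atoms: trifluoromethanesulfonic anhydride, O=S(=O)(C(F)(F)F)OS(=O)(=O)C(F)(F)F
Why: O-sulfonylation of a phenol with triflic anhydride and pyridine is routine even for di-ortho-substituted phenols, and neither the ester nor the aryl iodide reacts.

Step 3
Reactants: 3 methyl 3-iodo-5-methoxy-4-(trifluoromethylsulfonyloxy)benzoate; 4 1-(3,4,5-trimethoxyphenyl)propan-1-one (1.2 equiv)
Product: 6 methyl 7-methoxy-3-methyl-2-(3,4,5-trimethoxyphenyl)benzofuran-5-carboxylate, via alpha-aryl ketone triflate 5 (not isolated)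
Conditions: Pd2(dba)3 (2.5 mol %), Xantphos (6 mol %), Cs2CO3 (3 equiv, dried), toluene, 80 °C then 110 °C
Reagents that add atoms: none
Why: Zerovalent palladium inserts into the C–I bond of 3, the caesium enolate of 4 replaces iodide on the arylpalladium species and C–C reductive elimination gives ketone 5 (bond C3–C3a); 5 is more acidic than 4 and is deprotonated again, palladium inserts into the adjacent C–OTf bond, the enolate oxygen binds to the metal and C–O reductive elimination gives bond O1–C7a. The closest known reaction type is the Buchwald–Hartwig ketone alpha-arylation run in domino with intramolecular enolate O-arylation, which turns ortho-dihaloarenes and enolisable ketones into 2,3-disubstituted benzofurans with this kind of catalyst and base. Ring B, the only ring formed, closes by reductive elimination from a six-membered oxapalladacycle (Pd, C7a, C3a, C3, C2, O) to the five-membered furan, and closure through carbon does not compete because it would give a benzocyclobutene. No stereocentre results, since the alpha carbon of 5 is racemic and becomes the sp2 carbon C3. The step needs site selectivity between the two leaving groups, and the substrate secures it: the C–I bond is the weaker one and has a free ortho position, whereas the triflate carbon is flanked by iodine and methoxy, so iodide reacts first and C3a and C7a cannot be interchanged. The ester para to the triflate lowers the electron density at that carbon enough for the second, hindered insertion, and the tertiary alpha carbon of 5 resists a second intermolecular arylation.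

Step 4
Reactants: 6 methyl 7-methoxy-3-methyl-2-(3,4,5-trimethoxyphenyl)benzofuran-5-carboxylate
Product: 7 methyl (2S,3R)-7-methoxy-3-methyl-2-(3,4,5-trimethoxyphenyl)-2,3-dihydrobenzofuran-5-carboxylate (cis)
Conditions: [Ru(cod)(2-methylallyl)2] (5 mol %), 1,3-bis[(R)-1-(1-naphthyl)ethyl]imidazolinium tetrafluoroborate (10 mol %), KOtBu (12 mol %), n-hexane, 70 °C (catalyst preformation); then 6, toluene/n-hexane, H2 (100 bar), 40 °C
Reagents that add atoms: none
Why: Enantioselective hydrogenation of the benzofuran C2=C3 bond with a chiral ruthenium N-heterocyclic carbene catalyst, a reaction type established for 2-aryl, 3-alkyl and multiply substituted benzofurans, delivers both hydrogens to one face, so C2 and C3 are set together as cis while the ligand selects the face that gives (2S,3R) and the benzenoid rings and the ester stay untouched.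

Step 5
Reactants: 7 methyl (2S,3R)-7-methoxy-3-methyl-2-(3,4,5-trimethoxyphenyl)-2,3-dihydrobenzofuran-5-carboxylate
Product: 8 methyl (2R,3R)-7-methoxy-3-methyl-2-(3,4,5-trimethoxyphenyl)-2,3-dihydrobenzofuran-5-carboxylate (trans)
Conditions: CF3CO2H/CH2Cl2 (1:4), dilute, 0 °C to rt; crystallisation
Reagents that add atoms: none
Why: Acid-mediated epimerisation of a 2-aryl-2,3-dihydrobenzofuran, in which reversible heterolysis of the protonated benzylic C2–O1 bond (helped by the trimethoxyphenyl donor and by the para ester on the leaving phenol) and re-closure lead under thermodynamic control to the trans isomer, so that C2 becomes R under the control of the untouched (R) centre C3.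

Step 6
Reactants: 8 methyl (2R,3R)-7-methoxy-3-methyl-2-(3,4,5-trimethoxyphenyl)-2,3-dihydrobenzofuran-5-carboxylate
Product: 9 [(2R,3R)-7-methoxy-3-methyl-2-(3,4,5-trimethoxyphenyl)-2,3-dihydrobenzofuran-5-yl]methanol
Conditions: LiAlH4, THF, 0 °C; Fieser work-up
Reagents that add atoms: none
Why: Hydride reduction of an aromatic methyl ester to the benzylic alcohol, to which the aryl ethers and both stereocentres are inert.

Step 7
Reactants: 9 [(2R,3R)-7-methoxy-3-methyl-2-(3,4,5-trimethoxyphenyl)-2,3-dihydrobenzofuran-5-yl]methanol
Product: 10 (2R,3R)-7-methoxy-3-methyl-2-(3,4,5-trimethoxyphenyl)-2,3-dihydrobenzofuran-5-carbaldehyde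
Conditions: activated MnO2 (excess), CH2Cl2, rt
Reagents that add atoms: none
Why: Heterogeneous MnO2 oxidation of a benzylic alcohol stops at the aldehyde under neutral conditions that leave C2 and C3 alone.

Step 8
Reactants: 10 (2R,3R)-7-methoxy-3-methyl-2-(3,4,5-trimethoxyphenyl)-2,3-dihydrobenzofuran-5-carbaldehyde
Product: 11 (2R,3R)-7-methoxy-3-methyl-5-[(E)-prop-1-enyl]-2-(3,4,5-trimethoxyphenyl)-2,3-dihydrobenzofuran (target)
Conditions: 5-(ethylsulfonyl)-1-phenyl-1H-tetrazole, KN(SiMe3)2, DME, −60 °C; then 10, −60 °C to rt
Reagents that add atoms: 5-(ethylsulfonyl)-1-phenyl-1H-tetrazole, CCS(=O)(=O)c1nnnn1-c1ccccc1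
Why: Julia–Kocienski olefination, in which the metalated phenyltetrazolyl sulfone adds to the aromatic aldehyde and Smiles rearrangement followed by loss of SO2 and tetrazololate gives the alkene, with the (E) geometry strongly favoured for aryl aldehydes with a potassium base in DME and with no acidic hydrogen at C2 or C3.

## Compound list

1 | methyl vanillate | COC(=O)c1ccc(O)c(OC)c1 | starting material
2 | methyl 4-hydroxy-3-iodo-5-methoxybenzoate | COC(=O)c1cc(I)c(O)c(OC)c1 | intermediate
3 | methyl 3-iodo-5-methoxy-4-(trifluoromethylsulfonyloxy)benzoate | COC(=O)c1cc(I)c(OS(=O)(=O)C(F)(F)F)c(OC)c1 | intermediate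
4 | 1-(3,4,5-trimethoxyphenyl)propan-1-one | CCC(=O)c1cc(OC)c(OC)c(OC)c1 | starting material
5 | methyl 3-methoxy-5-[1-oxo-1-(3,4,5-trimethoxyphenyl)propan-2-yl]-4-(trifluoromethylsulfonyloxy)benzoate (racemic, centre erased in the same step) | COC(=O)c1cc(OC)c(OS(=O)(=O)C(F)(F)F)c(c1)C(C)C(=O)c1cc(OC)c(OC)c(OC)c1 | intermediate
6 | methyl 7-methoxy-3-methyl-2-(3,4,5-trimethoxyphenyl)benzofuran-5-carboxylate | COC(=O)c1cc(OC)c2oc(-c3cc(OC)c(OC)c(OC)c3)c(C)c2c1 | intermediate
7 | methyl (2S,3R)-7-methoxy-3-methyl-2-(3,4,5-trimethoxyphenyl)-2,3-dihydrobenzofuran-5-carboxylate (cis) | COC(=O)c1cc(OC)c2c(c1)[C@@H](C)[C@@H](c1cc(OC)c(OC)c(OC)c1)O2 | intermediate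
8 | methyl (2R,3R)-7-methoxy-3-methyl-2-(3,4,5-trimethoxyphenyl)-2,3-dihydrobenzofuran-5-carboxylate (trans) | COC(=O)c1cc(OC)c2c(c1)[C@@H](C)[C@H](c1cc(OC)c(OC)c(OC)c1)O2 | intermediate
9 | [(2R,3R)-7-methoxy-3-methyl-2-(3,4,5-trimethoxyphenyl)-2,3-dihydrobenzofuran-5-yl]methanol | OCc1cc(OC)c2c(c1)[C@@H](C)[C@H](c1cc(OC)c(OC)c(OC)c1)O2 | intermediate
10 | (2R,3R)-7-methoxy-3-methyl-2-(3,4,5-trimethoxyphenyl)-2,3-dihydrobenzofuran-5-carbaldehyde | O=Cc1cc(OC)c2c(c1)[C@@H](C)[C@H](c1cc(OC)c(OC)c(OC)c1)O2 | intermediate
11 | (2R,3R)-7-methoxy-3-methyl-5-[(E)-prop-1-enyl]-2-(3,4,5-trimethoxyphenyl)-2,3-dihydrobenzofuran | C/C=C/c1cc(OC)c2c(c1)[C@@H](C)[C@H](c1cc(OC)c(OC)c(OC)c1)O2 | target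

Total step count: 8
Longest linear sequence: 8 steps (1 to 11); ketone 4 is used as bought.

## Steps most likely to fail

**1. Step 4.** Hydrogen uptake at the tetrasubstituted, aryl-conjugated C2=C3 bond may be slow, and facial selectivity may be poor. The fallback gives up catalyst control in favour of resolution.
- It sets out from 6, which is hydrogenated over palladium on carbon (H2, 50 bar, EtOAc/AcOH, 50 °C) to the racemic cis ester F1.
- CF3CO2H in CH2Cl2, as in step 5, should equilibrate this to the racemic trans ester F2.
- The enantiomers are then separated by preparative chromatography on a chiral stationary phase.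
- The (2R,3R) fraction is 8, where the route is rejoined.

**2. Step 5.** The open benzylic cation may lose the proton at C3, which would erode the C3 configuration on re-protonation. It may also be captured by an electron-rich arene. The fallback sets the trans relationship without any cation and never passes through the cis compound.
- It sets out from 3 and 4, which are coupled with the same catalyst and Cs2CO3 at 70 °C. The reaction is stopped before ring closure so that 5 is isolated.
- Noyori–Ikariya transfer hydrogenation follows (RuCl(p-cymene)[(R,R)-TsDPEN], amine-rich HCO2H/Et3N, CH2Cl2, 30 °C). It runs with dynamic kinetic resolution of the labile alpha centre.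
- The catalyst should fix the carbinol centre and Felkin–Anh control the relative configuration, giving the (1R,2R) hydroxy triflate F3.
- Palladium-catalysed intramolecular C–O coupling then closes O1–C7a on the same triflate carbon (Pd(OAc)2, 2-(di-tert-butylphosphino)-1,1'-binaphthyl, Cs2CO3, toluene, 70 °C). Both centres are retained.
- The route is rejoined at 8.

**3. Step 3.** The triflyl group may be lost by S–O cleavage under carbonate. The domino may also stall after the first coupling because the di-ortho-substituted triflate resists insertion. The fallback keeps the alpha-arylation but closes the furan by acid cyclodehydration, so that O1 comes from the phenol.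
- It sets out from 2, which is protected (MOMCl, iPr2NEt, CH2Cl2) as the methoxymethyl ether F4.
- Alpha-arylation of 4 with F4 (Pd2(dba)3, Xantphos, Cs2CO3, toluene, 90 °C) should give the alpha-aryl ketone F5.
- p-TsOH·H2O in toluene at 80 °C removes the acetal and dehydrates the resulting ortho-hydroxyaryl ketone.
- The route is rejoined at 6.

## Further compounds

F1 | step 4 | racemic cis methyl 7-methoxy-3-methyl-2-(3,4,5-trimethoxyphenyl)-2,3-dihydrobenzofuran-5-carboxylate | COC(=O)c1cc(OC)c2c(c1)[C@@H](C)[C@@H](c1cc(OC)c(OC)c(OC)c1)O2.COC(=O)c1cc(OC)c2c(c1)[C@H](C)[C@H](c1cc(OC)c(OC)c(OC)c1)O2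
F2 | step 4 | racemic trans methyl 7-methoxy-3-methyl-2-(3,4,5-trimethoxyphenyl)-2,3-dihydrobenzofuran-5-carboxylate | COC(=O)c1cc(OC)c2c(c1)[C@@H](C)[C@H](c1cc(OC)c(OC)c(OC)c1)O2.COC(=O)c1cc(OC)c2c(c1)[C@H](C)[C@@H](c1cc(OC)c(OC)c(OC)c1)O2
F3 | step 5 | methyl 3-[(1R,2R)-1-hydroxy-1-(3,4,5-trimethoxyphenyl)propan-2-yl]-5-methoxy-4-(trifluoromethylsulfonyloxy)benzoate | COC(=O)c1cc(OC)c(OS(=O)(=O)C(F)(F)F)c(c1)[C@@H](C)[C@H](c1cc(OC)c(OC)c(OC)c1)O
F4 | step 3 | methyl 3-iodo-5-methoxy-4-(methoxymethoxy)benzoate | COCOc1c(I)cc(cc1OC)C(=O)OC
F5 | step 3 | methyl 3-methoxy-4-(methoxymethoxy)-5-[1-oxo-1-(3,4,5-trimethoxyphenyl)propan-2-yl]benzoate (racemic) | COCOc1c(OC)cc(cc1C(C)C(=O)c1cc(OC)c(OC)c(OC)c1)C(=O)OC
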